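**Retrosynthetic overview**
1. The target is 5-hydroxy-7-methoxy-2-tritriacontylchromone; the side chain is numbered C1′ (on pyranone C2) to C33′ and is cut between C6′ and C7′, giving 1-bromoheptacosane and a C6′ radical on the chromone half.
2. Enabling feature: pyranone C2 is at the ketone oxidation level, lies 1,3 to the C4 carbonyl, and together with the six methylenes C1′–C6′ makes seven carbons, i.e. a cycloheptanone. The aldol adduct of the acetophenone with cycloheptanone therefore holds the whole chromone half in a temporary seven-membered ring.
3. Key event: alkoxy-radical β-scission of the ring bond C2–C6′ of that cycloheptanol unveils the C2 ketone (the 1,3-diketone) and a C6′ radical, which nickel couples with the C27 bromide; acid in the same flask removes the MOM groups and closes the pyranone.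
4. Ring order: the benzene ring is bought (2′,6′-dihydroxy-4′-methoxyacetophenone); the cycloheptane ring is attached by aldol addition and opened in the key step; the pyranone ring (O1–C2, then C2=C3 by dehydration) is formed last.

Key step: step 4

Step 1
Reactants: 1 1-(2,6-dihydroxy-4-methoxyphenyl)ethan-1-one
Product: 2 1-[4-methoxy-2,6-bis(methoxymethoxy)phenyl]ethan-1-one
Conditions: NaH (2.2 equiv), DMF, 0 °C; MOMCl (2.4 equiv), 0 °C to rt
Reagents that add atoms: chloromethyl methyl ether (MOMCl), COCCl
Why: Williamson-type O-alkylation of both phenoxides (MOM protection); NaH breaks the chelate hydrogen bonds so that both hydroxyls react, and the acetals mask the phenols until the acid stage of step 4.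

Step 2
Reactants: 2 1-[4-methoxy-2,6-bis(methoxymethoxy)phenyl]ethan-1-one, 3 cycloheptanone
Product: 5 2-(1-hydroxycycloheptyl)-1-[4-methoxy-2,6-bis(methoxymethoxy)phenyl]ethan-1-one, via lithium enolate 4 (not isolated)
Conditions: LDA (1.05 equiv), THF, −78 °C; 3 (1.2 equiv), −78 °C; AcOH quench at −78 °C
Reagents that add atoms: none
Why: Directed aldol addition of the preformed lithium enolate (the only enolizable position of 2) to the ketone, with a cold acidic quench against retro-aldol; the new carbinol carbon carries two identical ring arms, so no stereocenter arises.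

Step 3
Reactants: 6 heptacosan-1-ol
Product: 7 1-bromoheptacosane
Conditions: CBr4 (1.3 equiv), PPh3 (1.4 equiv), CH2Cl2/THF, 35 °C
Reagents that add atoms: carbon tetrabromide, BrC(Br)(Br)Br
Why: Appel reaction, SN2 displacement of the alkoxyphosphonium group of a primary alcohol by bromide.

Step 4
Reactants: 5 2-(1-hydroxycycloheptyl)-1-[4-methoxy-2,6-bis(methoxymethoxy)phenyl]ethan-1-one, 7 1-bromoheptacosane
Product: 10 5-hydroxy-7-methoxy-2-tritriacontyl-4H-chromen-4-one, via bis-MOM 1,3-diketone 8 (not isolated), via dihydroxyaryl 1,3-diketone 9 (not isolated)
Conditions: Ir[dF(CF3)ppy]2(dtbbpy)PF6 (2 mol%), NiBr2·dme (10 mol%), dtbbpy (12 mol%), 2,4,6-collidine (2 equiv), 7 (1.5 equiv), PhCF3/MeCN 3:1, blue LEDs, 40 °C; then 3 M HCl in MeOH, 55 °C, same flask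
Reagents that add atoms: none
Why: Proposed new method: the photoexcited iridium complex and collidine remove the hydroxyl hydrogen of 5 by proton-coupled electron transfer, the tertiary alkoxy radical cleaves the ring bond C2–C6′ by β-scission, which turns the carbinol carbon into the C2 ketone (1,3 to the aryl ketone) and leaves a primary radical at C6′, and nickel joins this radical to 7 by oxidative addition of the C–Br bond to (dtbbpy)Ni(0), capture of the radical, reductive elimination from Ni(III) that forms C6′–C7′, and reduction of Ni(I) by Ir(II). The closest known reaction types are the nickel/photoredox ring-opening arylation of tertiary cycloalkanols through alkoxy radicals and the metallaphotoredox C(sp3)–C(sp3) coupling of alkyl radicals with primary alkyl bromides, and the proposal puts the alkyl bromide of the second in the place of the aryl halide of the first. In the acid stage both MOM acetals are cleaved and the pyranone ring closes by 6-exo-trig addition of a phenol oxygen to the C2 ketone followed by loss of water to the C2=C3 bond (the cyclodehydration that ends a Baker–Venkataraman chromone synthesis); the two ortho hydroxyls are equivalent, so only one chromone can form and the second hydroxyl is left as the 5-OH. No stereocenter is formed. The step needs β-scission of a ring bond and not of the exocyclic C2–C3 bond (loss of a phenacyl radical, a radical retro-aldol), which two ring bonds against one, the relief of cycloheptane strain and the polarity mismatch between the electrophilic phenacyl radical and the electrophilic alkoxy radical should secure, and it needs cross-coupling ahead of β-hydride elimination, which the excess of the primary bromide and the bipyridine ligand serve.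

**Compound list**
1 | 1-(2,6-dihydroxy-4-methoxyphenyl)ethan-1-one (2′,6′-dihydroxy-4′-methoxyacetophenone), achiral | CC(=O)c1c(O)cc(OC)cc1O | starting material
2 | 1-[4-methoxy-2,6-bis(methoxymethoxy)phenyl]ethan-1-one, achiral | CC(=O)c1c(OCOC)cc(OC)cc1OCOC | intermediate
3 | cycloheptanone | O=C1CCCCCC1 | starting material
4 | lithium 1-[4-methoxy-2,6-bis(methoxymethoxy)phenyl]ethen-1-olate (lithium enolate of 2) | C=C([O-])c1c(OCOC)cc(OC)cc1OCOC.[Li+] | intermediate
5 | 2-(1-hydroxycycloheptyl)-1-[4-methoxy-2,6-bis(methoxymethoxy)phenyl]ethan-1-one, achiral | COCOc1cc(OC)cc(OCOC)c1C(=O)CC1(O)CCCCCC1 | intermediate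
6 | heptacosan-1-ol | CCCCCCCCCCCCCCCCCCCCCCCCCCCO | starting material
7 | 1-bromoheptacosane | CCCCCCCCCCCCCCCCCCCCCCCCCCCBr | intermediate
8 | 1-[4-methoxy-2,6-bis(methoxymethoxy)phenyl]hexatriacontane-1,3-dione, achiral | COCOc1cc(OC)cc(OCOC)c1C(=O)CC(=O)CCCCCCCCCCCCCCCCCCCCCCCCCCCCCCCCC | intermediate
9 | 1-(2,6-dihydroxy-4-methoxyphenyl)hexatriacontane-1,3-dione, achiral | COc1cc(O)c(C(=O)CC(=O)CCCCCCCCCCCCCCCCCCCCCCCCCCCCCCCCC)c(O)c1 | intermediate
10 | 5-hydroxy-7-methoxy-2-tritriacontyl-4H-chromen-4-one, achiral | CCCCCCCCCCCCCCCCCCCCCCCCCCCCCCCCCc1cc(=O)c2c(O)cc(OC)cc2o1 | target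

**Step count and risks**
Total step count: 4. Longest linear sequence: 3 steps (steps 1, 2 and 4, from compound 1).

The three steps most likely to fail, the labelled step first:

Risk 1, step 4. Four processes threaten it. β-Scission may occur at the exocyclic C2–C3 bond instead of a ring bond, a radical retro-aldol that returns ketone 2 and cycloheptanone. The enolised 1,3-diketone may be oxidised further or may bind nickel as conversion rises. The bromide may be lost by protodehalogenation, β-hydride elimination or homocoupling before the C6′ radical is captured. Too small a driving force for the O–H activation would show as unchanged 5. The fallback uses known chemistry and forms the same C6′–C7′ bond. It sets out from 7 and 2. Bromide 7 is converted with magnesium in THF into heptacosylmagnesium bromide F1, which is coupled with commercial ethyl 7-bromoheptanoate under copper catalysis (Li2CuCl4, THF/NMP, −10 to 0 °C) to ethyl tetratriacontanoate F2. Lithium enolate 4, made from 2 with LDA (2.2 equiv of enolate), is acylated by F2 in a crossed Claisen condensation (THF, −78 to 0 °C) and gives the 1,3-diketone 8, where the fallback comes back to the route; the acid stage of step 4 then leads through 9 to 10.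

Risk 2, step 2. The aldol addition is reversible and the enolate can also deprotonate cycloheptanone, so proton transfer and retro-aldol cleavage on warming or work-up may return the two ketones. The fallback sets out from 3 and comes back at 5. Cycloheptanone 3 reacts with commercial 2-bromo-N-methoxy-N-methylacetamide and zinc (Reformatsky reaction, THF, 40 °C) to give 2-(1-hydroxycycloheptyl)-N-methoxy-N-methylacetamide F3. Commercial 5-methoxyresorcinol is protected (NaH, MOMCl, DMF) as 1-methoxy-3,5-bis(methoxymethoxy)benzene F4, which n-BuLi (THF, 0 °C) lithiates between the two MOM ethers (directed ortho-metalation) to [4-methoxy-2,6-bis(methoxymethoxy)phenyl]lithium F5. F5 is added at −78 °C to F3, whose hydroxyl has first been deprotonated with i-PrMgCl, and the Weinreb ketone synthesis delivers 5.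

Risk 3, step 3. The waxy alcohol dissolves poorly, so the Appel reaction may stall and the product may co-crystallise with triphenylphosphine oxide. The fallback sets out from 6 and comes back at 7. Alcohol 6 is converted (TsCl, pyridine, DMAP, CH2Cl2, 40 °C) into heptacosyl 4-methylbenzenesulfonate F6, and SN2 displacement with LiBr in 2-butanone at reflux gives 7.

**Further compounds**
F1 | step 4 | heptacosylmagnesium bromide | CCCCCCCCCCCCCCCCCCCCCCCCCCC[Mg]Br
F2 | step 4 | ethyl tetratriacontanoate | CCCCCCCCCCCCCCCCCCCCCCCCCCCCCCCCCC(=O)OCC
F3 | step 2 | 2-(1-hydroxycycloheptyl)-N-methoxy-N-methylacetamide | CON(C)C(=O)CC1(O)CCCCCC1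
F4 | step 2 | 1-methoxy-3,5-bis(methoxymethoxy)benzene | COCOc1cc(OC)cc(OCOC)c1
F5 | step 2 | [4-methoxy-2,6-bis(methoxymethoxy)phenyl]lithium | [Li]c1c(OCOC)cc(OC)cc1OCOC
F6 | step 3 | heptacosyl 4-methylbenzenesulfonate | CCCCCCCCCCCCCCCCCCCCCCCCCCCOS(=O)(=O)c1ccc(C)cc1
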